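**Retrosynthetic overview**

- The plan rests on ring A holding the C2 carbinol 1,3 to the quaternary C10 (through C1) and ring B holding the C8=C17 methylene next to C9. That pattern is what is left when a C2 aldehyde adds to C1 of an isopropenyl group (C10=C1) carried on C5 and the C10 cation is taken by C9 of a C8=C9 allylsilane.
- Target 27 ⇐ 7-deoxy compound 26 (C7–O, allylic hydroxylation) ⇐ trienal 25 (C1–C2 closes ring A, then C9–C10 closes ring B, in one operation).
- 25 ⇐ alkenyl chloride 20 (C8–C17, Negishi coupling) ⇐ alkylzinc from iodide 12 + gem-dichloroalkene 18 (C7–C8, trans-selective Negishi coupling); 18 comes from neryl acetate.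
- 12 ⇐ lactone 8: C4 by two enolate alkylations (methyl last, anti to isopropenyl); C5 by Rh/(S)-BINAP conjugate addition of an isopropenyl boronate to 5,6-dihydro-2H-pyran-2-one.

Key step: step 17

Remark: labdane carbon numbers are used for all intermediates; the allylsilane alkene C8=C9 has C7 and C11 trans (the backbone geometry the chair needs) and is (Z) by the CIP rules only because CH2Si outranks C7; the CH2OAc on C4 is the axial 4β carbon, C19.

**Step 1**
Reactants: 1 5,6-dihydro-2H-pyran-2-one; 2 2-isopropenyl-4,4,5,5-tetramethyl-1,3,2-dioxaborolane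
Product: 3 (S)-4-(prop-1-en-2-yl)tetrahydro-2H-pyran-2-one
Conditions: [Rh(cod)OH]2 (2.5 mol %), (S)-BINAP (6 mol %), 1,4-dioxane/H2O 10:1, 50 °C
Reagents that add atoms: none
Why: Hayashi–Miyaura Rh/BINAP asymmetric 1,4-addition of an alkenylboronate to an unsaturated lactone; the (S)-ligand should deliver the alkenyl group to the face that gives the (S)-lactone by the usual model for cyclic acceptors, which sets C5.

**Step 2**
Reactants: 3 (S)-4-(prop-1-en-2-yl)tetrahydro-2H-pyran-2-one; 4 tert-butyl(2-iodoethoxy)dimethylsilane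
Product: 6 (3R,4S)-3-[2-(tert-butyldimethylsilyloxy)ethyl]-4-(prop-1-en-2-yl)tetrahydro-2H-pyran-2-one, via lithium enolate of 3 5 (not isolated)
Conditions: LDA, THF, −78 °C; then 4, DMPU, −78 → −20 °C
Reagents that add atoms: none
Why: Lithium enolate alkylation (SN2) of the δ-lactone, which should enter anti to the isopropenyl group; the C4 configuration formed here is of no consequence because C4 is enolised again in step 3.

**Step 3**
Reactants: 6 (3R,4S)-3-[2-(tert-butyldimethylsilyloxy)ethyl]-4-(prop-1-en-2-yl)tetrahydro-2H-pyran-2-one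
Product: 8 (3S,4R)-3-[2-(tert-butyldimethylsilyloxy)ethyl]-3-methyl-4-(prop-1-en-2-yl)tetrahydro-2H-pyran-2-one, via lithium enolate of 6 7 (not isolated)
Conditions: LDA, THF, −78 °C; then MeI, −78 → −40 °C
Reagents that add atoms: iodomethane, CI
Why: Second lithium enolate alkylation; in the tetrasubstituted enolate A(1,2) strain turns the isopropenyl group pseudo-axial, so iodomethane should attack the opposite face and give the quaternary C4 (4S) with methyl trans to isopropenyl.

**Step 4**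
Reactants: 8 (3S,4R)-3-[2-(tert-butyldimethylsilyloxy)ethyl]-3-methyl-4-(prop-1-en-2-yl)tetrahydro-2H-pyran-2-one
Product: 9 (2S,3R)-2-[2-(tert-butyldimethylsilyloxy)ethyl]-2-methyl-3-(prop-1-en-2-yl)pentane-1,5-diol
Conditions: LiAlH4, THF, 0 °C; Fieser work-up
Reagents that add atoms: none
Why: Hydride reduction of the lactone to the 1,5-diol (C19–OH and C7–OH); the silyl ether and the alkene are inert and no stereocentre is touched.

**Step 5**
Reactants: 9 (2S,3R)-2-[2-(tert-butyldimethylsilyloxy)ethyl]-2-methyl-3-(prop-1-en-2-yl)pentane-1,5-diol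
Product: 11 (2S,3R)-2-[2-(tert-butyldimethylsilyloxy)ethyl]-2-methyl-3-(prop-1-en-2-yl)-5-(tosyloxy)pentyl acetate, via 5-monotosylate of 9 10 (not isolated)
Conditions: TsCl (1.05 equiv), Et3N, Me3N·HCl (cat.), CH2Cl2, 0 °C; then Ac2O, DMAP, 0 °C → rt
Reagents that add atoms: 4-toluenesulfonyl chloride, Cc1ccc(cc1)S(Cl)(=O)=O; acetic anhydride, CC(=O)OC(C)=O
Why: Selective sulfonylation of the unhindered C7 primary alcohol over the neopentyl C19 alcohol, followed in the same flask by DMAP-catalysed acetylation of the latter.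

**Step 6**
Reactants: 11 (2S,3R)-2-[2-(tert-butyldimethylsilyloxy)ethyl]-2-methyl-3-(prop-1-en-2-yl)-5-(tosyloxy)pentyl acetate
Product: 12 (2S,3R)-2-[2-(tert-butyldimethylsilyloxy)ethyl]-5-iodo-2-methyl-3-(prop-1-en-2-yl)pentyl acetate
Conditions: NaI, acetone, 55 °C
Reagents that add atoms: sodium iodide, [Na+].[I-]
Why: Finkelstein displacement (SN2) of the primary tosylate by iodide; the neopentyl acetate and the silyl ether are not affected.

**Step 7**
Reactants: 13 neryl acetate [(2Z)-3,7-dimethylocta-2,6-dien-1-yl acetate]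
Product: 15 (2Z)-3-methyl-6-oxohex-2-en-1-yl acetate, via ozonide of the 6,7-alkene 14 (not isolated)
Conditions: O3 (1.0 equiv, Sudan III end point), CH2Cl2, −78 °C; then PPh3, −78 °C → rt
Reagents that add atoms: ozone, [O-][O+]=O
Why: Ozonolysis with reductive work-up; ozone should take the electron-rich 6,7-alkene and spare the alkene deactivated by its allylic acetate, so the (Z)-alkene is kept.

**Step 8**
Reactants: 15 (2Z)-3-methyl-6-oxohex-2-en-1-yl acetate
Product: 16 (2Z)-7,7-dichloro-3-methylhepta-2,6-dien-1-yl acetate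
Conditions: PPh3 (4 equiv), CCl4 (2 equiv), THF, 60 °C
Reagents that add atoms: tetrachloromethane, ClC(Cl)(Cl)Cl
Why: Wittig-type dichloromethylenation of the aldehyde by Ph3P=CCl2 formed in the flask; the ester and the trisubstituted alkene are inert.

**Step 9**
Reactants: 16 (2Z)-7,7-dichloro-3-methylhepta-2,6-dien-1-yl acetate
Product: 17 (2Z)-7,7-dichloro-3-methylhepta-2,6-dien-1-ol
Conditions: K2CO3 (cat.), MeOH, 0 °C → rt
Reagents that add atoms: none
Why: Base-catalysed transesterification removes the allylic ester, so that no ionisable allylic acetate is present in the two palladium-catalysed steps.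

**Step 10**
Reactants: 17 (2Z)-7,7-dichloro-3-methylhepta-2,6-dien-1-ol
Product: 18 [(2Z)-7,7-dichloro-3-methylhepta-2,6-dien-1-yl]oxy(triethyl)silane
Conditions: TESCl, imidazole, CH2Cl2, 0 °C
Reagents that add atoms: chlorotriethylsilane, CC[Si](Cl)(CC)CC
Why: Silylation of the primary allylic alcohol; the TES ether is inert to Pd(0) and organozinc reagents and can later be removed beside a TBS ether and an allylsilane.

**Step 11**
Reactants: 12 (2S,3R)-2-[2-(tert-butyldimethylsilyloxy)ethyl]-5-iodo-2-methyl-3-(prop-1-en-2-yl)pentyl acetate; 18 [(2Z)-7,7-dichloro-3-methylhepta-2,6-dien-1-yl]oxy(triethyl)silane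
Product: 20 (2S,3R,6Z,10Z)-2-[2-(tert-butyldimethylsilyloxy)ethyl]-6-chloro-2,10-dimethyl-3-(prop-1-en-2-yl)-12-(triethylsilyloxy)dodeca-6,10-dien-1-yl acetate, via alkylzinc iodide from 12 19 (not isolated)
Conditions: Zn dust, LiCl, BrCH2CH2Br/TMSCl (cat.), THF, 40 °C; then 18, Pd(DPEphos)Cl2 (5 mol %), THF/DMF, 23 °C
Reagents that add atoms: none
Why: Direct zinc insertion into the primary iodide followed by Negishi coupling; palladium should insert into the C–Cl bond trans to the C9 substituent of the gem-dichloroalkene, so C7 ends up trans to C11 and the remaining chlorine cis to it, while ester, silyl ethers and alkenes tolerate the organozinc.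

**Step 12**
Reactants: 20 (2S,3R,6Z,10Z)-2-[2-(tert-butyldimethylsilyloxy)ethyl]-6-chloro-2,10-dimethyl-3-(prop-1-en-2-yl)-12-(triethylsilyloxy)dodeca-6,10-dien-1-yl acetate
Product: 21 (2S,3R,6Z,10Z)-2-[2-(tert-butyldimethylsilyloxy)ethyl]-2,10-dimethyl-3-(prop-1-en-2-yl)-12-(triethylsilyloxy)-6-[(trimethylsilyl)methyl]dodeca-6,10-dien-1-yl acetate
Conditions: Me3SiCH2MgCl, ZnCl2, THF, 0 °C; then 20, Pd(P(t-Bu)3)2 (5 mol %), THF/NMP, 50 °C
Reagents that add atoms: (trimethylsilyl)methylmagnesium chloride, C[Si](C)(C)C[Mg]Cl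
Why: Second Negishi coupling, of the alkenyl chloride, with retention of alkene geometry (bulky electron-rich phosphine for C–Cl insertion, zinc reagent without β-hydrogen), which should place CH2SiMe3 cis to C11 and give the allylsilane.

**Step 13**
Reactants: 21 (2S,3R,6Z,10Z)-2-[2-(tert-butyldimethylsilyloxy)ethyl]-2,10-dimethyl-3-(prop-1-en-2-yl)-12-(triethylsilyloxy)-6-[(trimethylsilyl)methyl]dodeca-6,10-dien-1-yl acetate
Product: 22 (2S,3R,6Z,10Z)-2-[2-(tert-butyldimethylsilyloxy)ethyl]-12-hydroxy-2,10-dimethyl-3-(prop-1-en-2-yl)-6-[(trimethylsilyl)methyl]dodeca-6,10-dien-1-yl acetate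
Conditions: PPTS (0.1 equiv), MeOH/CH2Cl2, 0 °C
Reagents that add atoms: none
Why: Mild acid-catalysed methanolysis of the primary TES ether; the TBS ether reacts far more slowly and pyridinium tosylate is too weak an acid to protodesilylate the allylsilane.

**Step 14**
Reactants: 22 (2S,3R,6Z,10Z)-2-[2-(tert-butyldimethylsilyloxy)ethyl]-12-hydroxy-2,10-dimethyl-3-(prop-1-en-2-yl)-6-[(trimethylsilyl)methyl]dodeca-6,10-dien-1-yl acetate
Product: 23 (2S,3R,6Z,10Z)-2-[2-(tert-butyldimethylsilyloxy)ethyl]-2,10-dimethyl-3-(prop-1-en-2-yl)-6-[(trimethylsilyl)methyl]dodeca-6,10-diene-1,12-diyl diacetate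
Conditions: Ac2O, pyridine, DMAP (cat.), CH2Cl2, 0 °C
Reagents that add atoms: acetic anhydride, CC(=O)OC(C)=O
Why: DMAP-catalysed acylation of the primary allylic alcohol installs the C15 acetate after the last palladium step; no other group reacts.

**Step 15**
Reactants: 23 (2S,3R,6Z,10Z)-2-[2-(tert-butyldimethylsilyloxy)ethyl]-2,10-dimethyl-3-(prop-1-en-2-yl)-6-[(trimethylsilyl)methyl]dodeca-6,10-diene-1,12-diyl diacetate
Product: 24 (2S,3R,6Z,10Z)-2-(2-hydroxyethyl)-2,10-dimethyl-3-(prop-1-en-2-yl)-6-[(trimethylsilyl)methyl]dodeca-6,10-diene-1,12-diyl diacetate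
Conditions: TBAF/AcOH (1:1, 1.5 equiv), THF, 0 °C → rt
Reagents that add atoms: none
Why: Fluoride cleavage of the primary TBS ether under acetic acid buffer, which keeps the medium non-basic so that both acetates stay, while the allyl–SiMe3 bond is much less prone to fluoride attack than the O–Si bond.

**Step 16**
Reactants: 24 (2S,3R,6Z,10Z)-2-(2-hydroxyethyl)-2,10-dimethyl-3-(prop-1-en-2-yl)-6-[(trimethylsilyl)methyl]dodeca-6,10-diene-1,12-diyl diacetate
Product: 25 (2S,3R,6Z,10Z)-2,10-dimethyl-2-(2-oxoethyl)-3-(prop-1-en-2-yl)-6-[(trimethylsilyl)methyl]dodeca-6,10-diene-1,12-diyl diacetate (the C5-branched trienal; labdane numbering 4S,5R)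
Conditions: Dess–Martin periodinane, pyridine, CH2Cl2, 0 °C → rt; used at once
Reagents that add atoms: none
Why: Dess–Martin oxidation of the primary alcohol to the C2 aldehyde under buffered, non-acidic conditions that leave allylsilane, alkenes and esters alone; the aldehyde has no α-stereocentre to lose.

**Step 17**
Reactants: 25 (2S,3R,6Z,10Z)-2,10-dimethyl-2-(2-oxoethyl)-3-(prop-1-en-2-yl)-6-[(trimethylsilyl)methyl]dodeca-6,10-diene-1,12-diyl diacetate
Product: 26 2α-hydroxylabda-8(17),13Z-diene-15,19-diyl diacetate (2R,4S,5R,9S,10R; 5α-H, 9α-H, 10β-CH3)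
Conditions: MeAlCl2 (3.5 equiv), CH2Cl2 (0.005 M), −78 °C; Et3N/MeOH quench, aq. Rochelle salt
Reagents that add atoms: none
Why: MeAlCl2 binds the C2 aldehyde, C1 of the isopropenyl group adds to C2 and the tertiary C10 cation is taken by C9 of the allylsilane, after which loss of silicon from C17 leaves only the C8=C17 methylene; the closest known reactions are the Lewis-acid Prins cyclisation of 5-methylhex-5-enals and aldehyde- or acetal-initiated cation–olefin polycyclisations ended by an allylsilane. Ring A closes 6-endo with respect to the C10=C1 π bond (carbonyl oxygen exocyclic) and ring B 6-endo with respect to C8=C9, both through chairs. C2 is set by the complexed oxygen sitting equatorial, away from the axial C19 arm, in a chair that the C5 stereocentre fixes by keeping its C6 arm equatorial. C10 is set by anti addition across C10=C1, which puts C9 equatorial on ring A and C20 axial (trans-decalin), and C9 by the trans C7–C8=C9–C11 backbone, which puts C11 equatorial. The step needs the aldehyde to attack the isopropenyl group and not the allylsilane, which ring size secures (six against eight atoms), and it needs capture of the C10 cation before ene-type proton loss from C20, for which a weakly basic chloroaluminate alkoxide, a strongly nucleophilic allylsilane and high dilution are chosen. The C13 alkene has no ring of workable size open to it and is deactivated by its allylic acetate.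

**Step 18**
Reactants: 26 2α-hydroxylabda-8(17),13Z-diene-15,19-diyl diacetate
Product: 27 2α,7α-dihydroxylabda-8(17),13Z-diene-15,19-diyl diacetate (2R,4S,5R,7R,9R,10S; CNP0171158.2)
Conditions: SeO2 (0.3 equiv), t-BuOOH (2.5 equiv), CH2Cl2, 0 °C → rt, stopped before enone formation
Reagents that add atoms: selenium dioxide, O=[Se]=O; tert-butyl hydroperoxide, CC(C)(C)OO
Why: Selenium dioxide allylic hydroxylation (ene reaction at C17 with removal of the axial 7α-hydrogen, then [2,3]-sigmatropic shift) should return the C8=C17 alkene and place the new hydroxyl axial on the α-face of C7; the C7 methylene is preferred over the C9 methine and the C13 alkene is deactivated by its allylic acetate.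

**Compound list**

1 | 5,6-dihydro-2H-pyran-2-one | O=C1C=CCCO1 | starting material
2 | 2-isopropenyl-4,4,5,5-tetramethyl-1,3,2-dioxaborolane | C=C(C)B1OC(C)(C)C(C)(C)O1 | starting material
3 | (S)-4-(prop-1-en-2-yl)tetrahydro-2H-pyran-2-one | O=C1C[C@@H](C(C)=C)CCO1 | intermediate
4 | tert-butyl(2-iodoethoxy)dimethylsilane | CC(C)(C)[Si](C)(C)OCCI | starting material
5 | lithium enolate of 3 [lithium (S)-4-(prop-1-en-2-yl)-5,6-dihydro-4H-pyran-2-olate] | [Li]OC1=C[C@@H](C(C)=C)CCO1 | intermediate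
6 | (3R,4S)-3-[2-(tert-butyldimethylsilyloxy)ethyl]-4-(prop-1-en-2-yl)tetrahydro-2H-pyran-2-one | CC(C)(C)[Si](C)(C)OCC[C@H]1C(=O)OCC[C@@H]1C(C)=C | intermediate
7 | lithium enolate of 6 | CC(C)(C)[Si](C)(C)OCCC1=C(O[Li])OCC[C@@H]1C(C)=C | intermediate
8 | (3S,4R)-3-[2-(tert-butyldimethylsilyloxy)ethyl]-3-methyl-4-(prop-1-en-2-yl)tetrahydro-2H-pyran-2-one | CC(C)(C)[Si](C)(C)OCC[C@]1(C)C(=O)OCC[C@@H]1C(C)=C | intermediate
9 | (2S,3R)-2-[2-(tert-butyldimethylsilyloxy)ethyl]-2-methyl-3-(prop-1-en-2-yl)pentane-1,5-diol | CC(C)(C)[Si](C)(C)OCC[C@](C)(CO)[C@@H](C(C)=C)CCO | intermediate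
10 | 5-monotosylate of 9 | CC(C)(C)[Si](C)(C)OCC[C@](C)(CO)[C@@H](C(C)=C)CCOS(=O)(=O)c1ccc(C)cc1 | intermediate
11 | (2S,3R)-2-[2-(tert-butyldimethylsilyloxy)ethyl]-2-methyl-3-(prop-1-en-2-yl)-5-(tosyloxy)pentyl acetate | CC(C)(C)[Si](C)(C)OCC[C@](C)(COC(C)=O)[C@@H](C(C)=C)CCOS(=O)(=O)c1ccc(C)cc1 | intermediate
12 | (2S,3R)-2-[2-(tert-butyldimethylsilyloxy)ethyl]-5-iodo-2-methyl-3-(prop-1-en-2-yl)pentyl acetate | CC(C)(C)[Si](C)(C)OCC[C@](C)(COC(C)=O)[C@@H](C(C)=C)CCI | intermediate
13 | neryl acetate | CC(C)=CCC/C(C)=C\COC(C)=O | starting material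
14 | (2Z)-5-(5,5-dimethyl-1,2,4-trioxolan-3-yl)-3-methylpent-2-en-1-yl acetate (ozonide) | CC1(C)OOC(CC/C(C)=C\COC(C)=O)O1 | intermediate
15 | (2Z)-3-methyl-6-oxohex-2-en-1-yl acetate | O=CCC/C(C)=C\COC(C)=O | intermediate
16 | (2Z)-7,7-dichloro-3-methylhepta-2,6-dien-1-yl acetate | ClC(Cl)=CCC/C(C)=C\COC(C)=O | intermediate
17 | (2Z)-7,7-dichloro-3-methylhepta-2,6-dien-1-ol | ClC(Cl)=CCC/C(C)=C\CO | intermediate
18 | [(2Z)-7,7-dichloro-3-methylhepta-2,6-dien-1-yl]oxy(triethyl)silane | ClC(Cl)=CCC/C(C)=C\CO[Si](CC)(CC)CC | intermediate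
19 | alkylzinc iodide from 12 (zinc on C7) | CC(C)(C)[Si](C)(C)OCC[C@](C)(COC(C)=O)[C@@H](C(C)=C)CC[Zn]I | intermediate
20 | (2S,3R,6Z,10Z)-2-[2-(tert-butyldimethylsilyloxy)ethyl]-6-chloro-2,10-dimethyl-3-(prop-1-en-2-yl)-12-(triethylsilyloxy)dodeca-6,10-dien-1-yl acetate | CC(C)(C)[Si](C)(C)OCC[C@](C)(COC(C)=O)[C@@H](C(C)=C)CC/C(Cl)=C/CC/C(C)=C\CO[Si](CC)(CC)CC | intermediate
21 | (2S,3R,6Z,10Z)-2-[2-(tert-butyldimethylsilyloxy)ethyl]-2,10-dimethyl-3-(prop-1-en-2-yl)-12-(triethylsilyloxy)-6-[(trimethylsilyl)methyl]dodeca-6,10-dien-1-yl acetate | CC(C)(C)[Si](C)(C)OCC[C@](C)(COC(C)=O)[C@@H](C(C)=C)CC/C(C[Si](C)(C)C)=C/CC/C(C)=C\CO[Si](CC)(CC)CC | intermediate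
22 | (2S,3R,6Z,10Z)-2-[2-(tert-butyldimethylsilyloxy)ethyl]-12-hydroxy-2,10-dimethyl-3-(prop-1-en-2-yl)-6-[(trimethylsilyl)methyl]dodeca-6,10-dien-1-yl acetate | CC(C)(C)[Si](C)(C)OCC[C@](C)(COC(C)=O)[C@@H](C(C)=C)CC/C(C[Si](C)(C)C)=C/CC/C(C)=C\CO | intermediate
23 | (2S,3R,6Z,10Z)-2-[2-(tert-butyldimethylsilyloxy)ethyl]-2,10-dimethyl-3-(prop-1-en-2-yl)-6-[(trimethylsilyl)methyl]dodeca-6,10-diene-1,12-diyl diacetate | CC(C)(C)[Si](C)(C)OCC[C@](C)(COC(C)=O)[C@@H](C(C)=C)CC/C(C[Si](C)(C)C)=C/CC/C(C)=C\COC(C)=O | intermediate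
24 | (2S,3R,6Z,10Z)-2-(2-hydroxyethyl)-2,10-dimethyl-3-(prop-1-en-2-yl)-6-[(trimethylsilyl)methyl]dodeca-6,10-diene-1,12-diyl diacetate | OCC[C@](C)(COC(C)=O)[C@@H](C(C)=C)CC/C(C[Si](C)(C)C)=C/CC/C(C)=C\COC(C)=O | intermediate
25 | (2S,3R,6Z,10Z)-2,10-dimethyl-2-(2-oxoethyl)-3-(prop-1-en-2-yl)-6-[(trimethylsilyl)methyl]dodeca-6,10-diene-1,12-diyl diacetate | O=CC[C@](C)(COC(C)=O)[C@@H](C(C)=C)CC/C(C[Si](C)(C)C)=C/CC/C(C)=C\COC(C)=O | intermediate
26 | 2α-hydroxylabda-8(17),13Z-diene-15,19-diyl diacetate | C=C1CC[C@H]2[C@@](C)(COC(C)=O)C[C@H](O)C[C@]2(C)[C@H]1CC/C(C)=C\COC(C)=O | intermediate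
27 | 2α,7α-dihydroxylabda-8(17),13Z-diene-15,19-diyl diacetate (CNP0171158.2) | C=C1[C@H](O)C[C@H]2[C@@](C)(COC(C)=O)C[C@H](O)C[C@]2(C)[C@H]1CC/C(C)=C\COC(C)=O | target

**Step count and risks**

Total: 18 steps. Longest linear sequence: 14 steps (steps 1–6 and 11–18).

Steps most likely to fail:

1. Step 17. After the first C–C bond, proton transfer from C20 to the aluminium-bound oxygen (the carbonyl-ene outcome) or protodesilylation of the allylsilane may outrun closure of ring B. The cascade would then be started from an oxocarbenium ion, which cannot pass a proton to its own oxygen. Aldehyde 25 would be converted with propane-1,3-diol and PPTS (MgSO4, CH2Cl2) into the 2-substituted 1,3-dioxane of 25 F1. TiCl4 at −78 °C (acetal-initiated cation–olefin cyclisation ended by an allylsilane) should give the 2-O-(3-hydroxypropyl) ether of 26 F2. Dess–Martin oxidation to the 2-O-(3-oxopropyl) ether of 26 F3 and β-elimination of acrolein with DBU would release 26, where the route is rejoined before step 18.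

2. Step 11. Insertion of palladium may not discriminate well between the two C–Cl bonds, a second substitution may follow, or the functionalised alkylzinc may be lost by protonolysis or β-hydride transfer. The C8=C9 alkene would then be made by olefination. Iodide 12 would alkylate methylenetriphenylphosphorane to give the one-carbon-extended phosphonium iodide F4 (phosphorus on C8). NaHMDS would give its ylide F5, iodine the α-iodophosphonium iodide F6, and NaHMDS again the α-iodo ylide F7. Wittig reaction of F7 with aldehyde 15 (Zhao-type iodo-olefination, iodine cis to C11) should give the (8Z)-alkenyl iodide 15,19-diacetate F8. Methanolysis (K2CO3, MeOH) to the alkenyl iodide 15,19-diol F9, Kumada coupling with Me3SiCH2MgCl and Pd(PPh3)4 to the allylsilane 15,19-diol F10, and acetylation of both alcohols would rejoin the route at 23.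

3. Step 2. The β-silyloxy iodide is a slow electrophile, so loss of HI from it, incomplete conversion and dialkylation may cut the yield. The arm would then be brought in by carbonyl addition. The lithium enolate 5 of lactone 3 would add to (tert-butyldimethylsilyloxy)acetaldehyde to give the β-hydroxy lactone (aldol adduct) F11. Mesylation would give the mesylate F12, and elimination with DBU the α-alkylidene lactone F13. Conjugate reduction with Stryker's reagent should give 6, whose C4 configuration is again of no consequence, and the route is rejoined at step 3.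

**Further compounds**

F1 | step 17 | 1,3-dioxane acetal of 25 | C1COC(C[C@](C)(COC(C)=O)[C@@H](C(C)=C)CC/C(C[Si](C)(C)C)=C/CC/C(C)=C\COC(C)=O)OC1
F2 | step 17 | 2-O-(3-hydroxypropyl) ether of 26 | C=C1CC[C@H]2[C@@](C)(COC(C)=O)C[C@H](OCCCO)C[C@]2(C)[C@H]1CC/C(C)=C\COC(C)=O
F3 | step 17 | 2-O-(3-oxopropyl) ether of 26 | C=C1CC[C@H]2[C@@](C)(COC(C)=O)C[C@H](OCCC=O)C[C@]2(C)[C@H]1CC/C(C)=C\COC(C)=O
F4 | step 11 | one-carbon-extended phosphonium iodide from 12 | CC(C)(C)[Si](C)(C)OCC[C@](C)(COC(C)=O)[C@@H](C(C)=C)CCC[P+](c1ccccc1)(c1ccccc1)c1ccccc1.[I-]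
F5 | step 11 | ylide of F4 | CC(C)(C)[Si](C)(C)OCC[C@](C)(COC(C)=O)[C@@H](C(C)=C)CCC=P(c1ccccc1)(c1ccccc1)c1ccccc1
F6 | step 11 | α-iodophosphonium iodide | CC(C)(C)[Si](C)(C)OCC[C@](C)(COC(C)=O)[C@@H](C(C)=C)CCC(I)[P+](c1ccccc1)(c1ccccc1)c1ccccc1.[I-]
F7 | step 11 | α-iodo ylide | CC(C)(C)[Si](C)(C)OCC[C@](C)(COC(C)=O)[C@@H](C(C)=C)CCC(I)=P(c1ccccc1)(c1ccccc1)c1ccccc1
F8 | step 11 | (8Z)-alkenyl iodide 15,19-diacetate | CC(C)(C)[Si](C)(C)OCC[C@](C)(COC(C)=O)[C@@H](C(C)=C)CC/C(I)=C/CC/C(C)=C\COC(C)=O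
F9 | step 11 | alkenyl iodide 15,19-diol | CC(C)(C)[Si](C)(C)OCC[C@](C)(CO)[C@@H](C(C)=C)CC/C(I)=C/CC/C(C)=C\CO
F10 | step 11 | allylsilane 15,19-diol | CC(C)(C)[Si](C)(C)OCC[C@](C)(CO)[C@@H](C(C)=C)CC/C(C[Si](C)(C)C)=C/CC/C(C)=C\CO
F11 | step 2 | β-hydroxy lactone (aldol adduct) | CC(C)(C)[Si](C)(C)OCC(O)[C@H]1C(=O)OCC[C@@H]1C(C)=C
F12 | step 2 | mesylate of F11 | CC(C)(C)[Si](C)(C)OCC(OS(C)(=O)=O)[C@H]1C(=O)OCC[C@@H]1C(C)=C
F13 | step 2 | α-alkylidene lactone | CC(C)(C)[Si](C)(C)OCC=C1C(=O)OCC[C@@H]1C(C)=C
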